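The oxolane is closed last, by dehydrogenative C–O bond formation between C2, the benzylic carbon of the catechol-derived ring, and the ring oxygen O1. The step exploits two features: the para-oxygen of that aryl ring, which lets DDQ abstract hydride from the C2–H bond, and the 1,4-diol made up of the C3 hydroxymethyl and the exocyclic carbinol, which is masked as a γ-lactone. The precursor is therefore an all-cis α-benzyl-β-hydroxymethyl-γ-aryl butyrolactone, assembled by Stobbe condensation, an auxiliary-controlled anti-aldol/lactonisation and a face-selective hydrogenation. The lactone fixes the cis ring fusion, deactivates the second benzylic position and turns the new aryl group exo; hydride reduction and hydrogenolysis then release the target.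

Key step: step 6

Locants used below: C7 = oxolane C2 (bears the catechol ring), C8 = oxolane C3, C9 = its hydroxymethyl carbon, C8' = oxolane C4, C9' = oxolane C5, C7' = the exocyclic carbinol carbon.

Assumption: the MgCl2-catalysed anti-aldol is taken to follow the chelated Z-enolate model (aldehyde approaches anti to the auxiliary benzyl group), which is why the (R)-auxiliary is chosen; with the opposite sense the (S)-auxiliary would be used.

Step 1
Reactants: 1 3,4-bis(benzyloxy)benzaldehyde; 2 dimethyl succinate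
Product: 3 (E)-4-[3,4-bis(benzyloxy)phenyl]-3-(methoxycarbonyl)but-3-enoic acid
Conditions: NaOMe (1.5 equiv), MeOH, reflux; then aq HCl
Reagents that add atoms: none
Why: Stobbe condensation, in which the succinate enolate adds to the non-enolisable aldehyde and the sequence is driven to the half-ester carboxylate, which should form with the thermodynamically preferred E geometry (aryl trans to the ester); no stereocentre is created.

Step 2
Reactants: 3 (E)-4-[3,4-bis(benzyloxy)phenyl]-3-(methoxycarbonyl)but-3-enoic acid; 4 (R)-4-benzyloxazolidin-2-one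
Product: 6 (R)-4-benzyl-3-[(E)-4-[3,4-bis(benzyloxy)phenyl]-3-(methoxycarbonyl)but-3-enoyl]oxazolidin-2-one, via mixed pivalic anhydride 5 (not isolated)
Conditions: PivCl, Et3N, THF, −20 °C; then 4, LiCl, −20 °C to rt
Reagents that add atoms: none
Why: N-acylation of the oxazolidinone through the mixed anhydride should occur only at the free carboxyl group and leave the conjugated methyl ester and the alkene geometry untouched.

Step 3
Reactants: 6 (R)-4-benzyl-3-[(E)-4-[3,4-bis(benzyloxy)phenyl]-3-(methoxycarbonyl)but-3-enoyl]oxazolidin-2-one; 7 4-(benzyloxy)-3-methoxybenzaldehyde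
Product: 10 (R)-4-benzyl-3-{(2R,3S,4E)-2-[4-(benzyloxy)-3-methoxyphenyl]-4-[3,4-bis(benzyloxy)benzylidene]-5-oxooxolane-3-carbonyl}oxazolidin-2-one, via silyl ether aldol adduct 8 (not isolated), via hydroxy ester aldol adduct 9 (not isolated)
Conditions: MgCl2 (0.2 equiv), Et3N, TMSCl, EtOAc, rt; then 1 M HCl, THF, rt; then PPTS (cat.), PhMe, 60 °C
Reagents that add atoms: none
Why: Magnesium-halide-catalysed direct anti-aldol reaction of an N-acyloxazolidinone, in which the chelated Z-enolate should react at its α-carbon on the face opposite the auxiliary benzyl group to set C8' and C7' in an anti relationship, after which desilylation lets the C7' hydroxyl close onto the conjugated methyl ester so that the anti relationship becomes the cis-disubstituted γ-lactone.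

Step 4
Reactants: 10 (R)-4-benzyl-3-{(2R,3S,4E)-2-[4-(benzyloxy)-3-methoxyphenyl]-4-[3,4-bis(benzyloxy)benzylidene]-5-oxooxolane-3-carbonyl}oxazolidin-2-one
Product: 11 (3E,4R,5R)-5-[4-(benzyloxy)-3-methoxyphenyl]-3-[3,4-bis(benzyloxy)benzylidene]-4-(hydroxymethyl)oxolan-2-one
Conditions: NaBH4, THF/H2O (4:1), 0 °C to rt
Reagents that add atoms: none
Why: Reductive cleavage of the auxiliary, in which borohydride should reduce the activated imide carbonyl to the primary alcohol while the less electrophilic cross-conjugated lactone survives; no stereocentre is touched.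

Step 5
Reactants: 11 (3E,4R,5R)-5-[4-(benzyloxy)-3-methoxyphenyl]-3-[3,4-bis(benzyloxy)benzylidene]-4-(hydroxymethyl)oxolan-2-one
Product: 12 (3R,4R,5R)-5-[4-(benzyloxy)-3-methoxyphenyl]-3-[3,4-bis(benzyloxy)benzyl]-4-(hydroxymethyl)oxolan-2-one
Conditions: H2 (1 atm), 10% Pd/C, Ph2S (0.01 equiv), EtOAc, rt
Reagents that add atoms: none
Why: Heterogeneous catalytic hydrogenation should add both hydrogens syn from the lactone face opposite the cis C8' hydroxymethyl and C7' aryl groups, which sets C8 with the benzyl group cis to both (all-cis lactone), while the sulfide-poisoned catalyst should spare the aryl benzyl ethers and the benzylic lactone C–O bond.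

Step 6
Reactants: 12 (3R,4R,5R)-5-[4-(benzyloxy)-3-methoxyphenyl]-3-[3,4-bis(benzyloxy)benzyl]-4-(hydroxymethyl)oxolan-2-one
Product: 14 (1S,4R,5R,8S)-8-[3,4-bis(benzyloxy)phenyl]-4-[4-(benzyloxy)-3-methoxyphenyl]-3,7-dioxabicyclo[3.3.0]octan-2-one, via benzylic cation 13 (not isolated)
Conditions: DDQ (1.1 equiv), 4 Å MS, CH2Cl2, 0 °C to rt
Reagents that add atoms: none
Why: DDQ should form a charge-transfer complex with the 3,4-bis(benzyloxy)phenyl ring and abstract hydride from the C7 methylene, the para-benzyloxy oxygen stabilising cation 13 as a quinone-methide-type oxocarbenium ion that is captured by the C9' hydroxyl with loss of a proton to the hydroquinone anion. The closest known reaction type is the DDQ-mediated benzylic C–H oxidation of para-alkoxy arylalkanes with oxygen trapping, as in benzylic alkoxylation and the oxidative conversion of para-methoxybenzyl ethers of 1,3-diols into cyclic acetals. The oxolane closes in a 5-exo-trig mode, the oxygen adding to the exocyclic carbon of the quinoid C7=C(aryl) unit. The new C7 stereocentre is substrate-controlled: the cis arrangement of the C8 benzyl and C8' hydroxymethyl groups enforces a cis ring fusion, and the planar cation should be attacked in the conformer that turns the aryl group away from the lactone carbonyl to the convex face, giving the 2,3-trans (7S) ether. The step needs site selectivity for C7–H over the C7' benzylic hydrogen and the benzyl ether methylenes, which is secured because C7' carries the electron-withdrawing lactone acyloxy group and the O-benzyl methylenes sit on unactivated phenyl rings. Over-oxidation should be held back because the remaining C7 hydrogen of 14 lies on the concave face of the bicycle.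

Step 7
Reactants: 14 (1S,4R,5R,8S)-8-[3,4-bis(benzyloxy)phenyl]-4-[4-(benzyloxy)-3-methoxyphenyl]-3,7-dioxabicyclo[3.3.0]octan-2-one
Product: 15 {(2S,3R,4R)-2-[3,4-bis(benzyloxy)phenyl]-4-[(R)-[4-(benzyloxy)-3-methoxyphenyl](hydroxy)methyl]oxolan-3-yl}methanol
Conditions: LiAlH4, THF, 0 °C
Reagents that add atoms: none
Why: Hydride reduction of the γ-lactone to the 1,4-diol cleaves only the acyl C–O bond, so the configurations at C7', C8', C8 and C7 should be retained.

Step 8
Reactants: 15 {(2S,3R,4R)-2-[3,4-bis(benzyloxy)phenyl]-4-[(R)-[4-(benzyloxy)-3-methoxyphenyl](hydroxy)methyl]oxolan-3-yl}methanol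
Product: 16 target
Conditions: H2 (1 atm), 10% Pd/C, EtOAc/MeOH, rt
Reagents that add atoms: none
Why: Hydrogenolysis of the three aryl benzyl ethers under neutral conditions at atmospheric pressure should be much faster than cleavage of the benzylic C–O bonds at C7 and C7', so no stereocentre is touched.

Compound list

1 | 3,4-bis(benzyloxy)benzaldehyde | O=Cc1ccc(OCc2ccccc2)c(OCc2ccccc2)c1 | starting material
2 | dimethyl succinate | COC(=O)CCC(=O)OC | starting material
3 | (E)-4-[3,4-bis(benzyloxy)phenyl]-3-(methoxycarbonyl)but-3-enoic acid | OC(=O)C/C(=C\c1ccc(OCc2ccccc2)c(OCc2ccccc2)c1)C(=O)OC | intermediate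
4 | (R)-4-benzyloxazolidin-2-one | O=C1N[C@H](Cc2ccccc2)CO1 | starting material
5 | mixed pivalic anhydride of 3 | CC(C)(C)C(=O)OC(=O)C/C(=C\c1ccc(OCc2ccccc2)c(OCc2ccccc2)c1)C(=O)OC | intermediate
6 | (R)-4-benzyl-3-[(E)-4-[3,4-bis(benzyloxy)phenyl]-3-(methoxycarbonyl)but-3-enoyl]oxazolidin-2-one | O=C(C/C(=C\c1ccc(OCc2ccccc2)c(OCc2ccccc2)c1)C(=O)OC)N1[C@H](Cc2ccccc2)COC1=O | intermediate
7 | 4-(benzyloxy)-3-methoxybenzaldehyde | COc1cc(C=O)ccc1OCc1ccccc1 | starting material
8 | methyl (2E,3S,4R)-4-[4-(benzyloxy)-3-methoxyphenyl]-2-[3,4-bis(benzyloxy)benzylidene]-3-[(R)-4-benzyl-2-oxooxazolidine-3-carbonyl]-4-(trimethylsilyloxy)butanoate | COc1cc([C@H](O[Si](C)(C)C)[C@@H](C(=O)N2[C@H](Cc3ccccc3)COC2=O)/C(=C\c2ccc(OCc3ccccc3)c(OCc3ccccc3)c2)C(=O)OC)ccc1OCc1ccccc1 | intermediate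
9 | methyl (2E,3S,4R)-4-[4-(benzyloxy)-3-methoxyphenyl]-2-[3,4-bis(benzyloxy)benzylidene]-3-[(R)-4-benzyl-2-oxooxazolidine-3-carbonyl]-4-hydroxybutanoate | COc1cc([C@H](O)[C@@H](C(=O)N2[C@H](Cc3ccccc3)COC2=O)/C(=C\c2ccc(OCc3ccccc3)c(OCc3ccccc3)c2)C(=O)OC)ccc1OCc1ccccc1 | intermediate
10 | (R)-4-benzyl-3-{(2R,3S,4E)-2-[4-(benzyloxy)-3-methoxyphenyl]-4-[3,4-bis(benzyloxy)benzylidene]-5-oxooxolane-3-carbonyl}oxazolidin-2-one | COc1cc([C@@H]2OC(=O)/C(=C/c3ccc(OCc4ccccc4)c(OCc4ccccc4)c3)[C@@H]2C(=O)N2[C@H](Cc3ccccc3)COC2=O)ccc1OCc1ccccc1 | intermediate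
11 | (3E,4R,5R)-5-[4-(benzyloxy)-3-methoxyphenyl]-3-[3,4-bis(benzyloxy)benzylidene]-4-(hydroxymethyl)oxolan-2-one | COc1cc([C@@H]2OC(=O)/C(=C/c3ccc(OCc4ccccc4)c(OCc4ccccc4)c3)[C@@H]2CO)ccc1OCc1ccccc1 | intermediate
12 | (3R,4R,5R)-5-[4-(benzyloxy)-3-methoxyphenyl]-3-[3,4-bis(benzyloxy)benzyl]-4-(hydroxymethyl)oxolan-2-one (all-cis) | COc1cc([C@@H]2OC(=O)[C@H](Cc3ccc(OCc4ccccc4)c(OCc4ccccc4)c3)[C@@H]2CO)ccc1OCc1ccccc1 | intermediate
13 | C7 benzylic cation of 12, ion pair with the hydroquinone monoanion from DDQ | COc1cc([C@@H]2OC(=O)[C@H]([CH+]c3ccc(OCc4ccccc4)c(OCc4ccccc4)c3)[C@@H]2CO)ccc1OCc1ccccc1.[O-]c1c(Cl)c(Cl)c(O)c(C#N)c1C#N | intermediate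
14 | (1S,4R,5R,8S)-8-[3,4-bis(benzyloxy)phenyl]-4-[4-(benzyloxy)-3-methoxyphenyl]-3,7-dioxabicyclo[3.3.0]octan-2-one (cis-fused; C8 aryl exo, C4 aryl endo) | COc1cc([C@@H]2OC(=O)[C@H]3[C@@H]2CO[C@@H]3c2ccc(OCc4ccccc4)c(OCc4ccccc4)c2)ccc1OCc1ccccc1 | intermediate
15 | {(2S,3R,4R)-2-[3,4-bis(benzyloxy)phenyl]-4-[(R)-[4-(benzyloxy)-3-methoxyphenyl](hydroxy)methyl]oxolan-3-yl}methanol | COc1cc([C@H](O)[C@H]2CO[C@H](c3ccc(OCc4ccccc4)c(OCc4ccccc4)c3)[C@H]2CO)ccc1OCc1ccccc1 | intermediate
16 | 4-{(2S,3R,4R)-4-[(R)-hydroxy(4-hydroxy-3-methoxyphenyl)methyl]-3-(hydroxymethyl)oxolan-2-yl}benzene-1,2-diol | COc1cc([C@H](O)[C@H]2CO[C@H](c3ccc(O)c(O)c3)[C@H]2CO)ccc1O | target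

Total step count: 8. Longest linear sequence: 8 steps (1 and 2 to 16).

Steps most likely to fail

Step 6 (key step). The newly formed benzylic ether may be oxidised further, cation 13 may lose the C8 proton and fall back to the arylidene lactone, or the strained all-cis lactone may undergo acyl migration to the primary hydroxyl before it is oxidised. The fallback sets out from 11 and comes back at 14, so that steps 5 and 6 are bypassed. The ring is closed from the alkene: NIS (NaHCO3, MeCN, 0 °C) should effect a 5-endo iodoetherification in which anti addition across the E-alkene places the aryl group exo, giving (1R,4R,5R,8R)-8-[3,4-bis(benzyloxy)phenyl]-4-[4-(benzyloxy)-3-methoxyphenyl]-1-iodo-3,7-dioxabicyclo[3.3.0]octan-2-one F1. Radical deiodination (Bu3SnH, AIBN, PhH, 80 °C) then delivers hydrogen to the ring-fusion carbon on the convex face and should give 14.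

Step 3. The cross-conjugated enolate of 6 may react at its γ-carbon or let the double bond migrate, the bulky alkenyl substituent may erode the anti selectivity, and the electron-rich benzylic carbinol may ionise during lactonisation. The fallback sets out from 3 and comes back at 12, fixing C8 before the aldol reaction so that the donor is a saturated imide. Asymmetric hydrogenation of 3 with [Rh(cod)((S,S)-Et-DuPhos)]BF4 (H2, MeOH; the ligand antipode is exchanged if the sense of induction proves opposite) should give (R)-4-[3,4-bis(benzyloxy)phenyl]-3-(methoxycarbonyl)butanoic acid F2. Activation as its mixed pivalic anhydride F3 and acylation of 4 as in step 2 give methyl (R)-2-[3,4-bis(benzyloxy)benzyl]-4-[(R)-4-benzyl-2-oxooxazolidin-3-yl]-4-oxobutanoate F4. The MgCl2-catalysed anti-aldol with 7 under the conditions of step 3 proceeds through the silyl ether aldol adduct F5 and the hydroxy ester aldol adduct F6 to the all-cis lactone imide F7, and NaBH4 reduction as in step 4 leads to 12.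

Step 5. Hydrogen may cleave aryl benzyl ethers or the benzylic lactone C–O bond, the hydroxyl group may steer delivery to the wrong face, the double bond may migrate into the ring, or the strained all-cis lactone may epimerise at C8. The fallback sets out from 11 and comes back at 12 and replaces surface hydrogenation by an ionic reduction. Conjugate hydride addition with LiBH(s-Bu)3 (2.2 equiv, THF, −78 °C) followed by kinetic protonation of the lactone enolate with a hindered phenol on the face opposite the C8' and C7' substituents should give the same all-cis lactone 12. This fallback makes no new compound (F0).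

Further compounds

F1 | step 6 | (1R,4R,5R,8R)-8-[3,4-bis(benzyloxy)phenyl]-4-[4-(benzyloxy)-3-methoxyphenyl]-1-iodo-3,7-dioxabicyclo[3.3.0]octan-2-one | COc1cc([C@@H]2OC(=O)[C@@]3(I)[C@@H]2CO[C@@H]3c2ccc(OCc4ccccc4)c(OCc4ccccc4)c2)ccc1OCc1ccccc1
F2 | step 3 | (R)-4-[3,4-bis(benzyloxy)phenyl]-3-(methoxycarbonyl)butanoic acid | OC(=O)C[C@@H](Cc1ccc(OCc2ccccc2)c(OCc2ccccc2)c1)C(=O)OC
F3 | step 3 | mixed pivalic anhydride of F2 | CC(C)(C)C(=O)OC(=O)C[C@@H](Cc1ccc(OCc2ccccc2)c(OCc2ccccc2)c1)C(=O)OC
F4 | step 3 | methyl (R)-2-[3,4-bis(benzyloxy)benzyl]-4-[(R)-4-benzyl-2-oxooxazolidin-3-yl]-4-oxobutanoate | O=C(C[C@@H](Cc1ccc(OCc2ccccc2)c(OCc2ccccc2)c1)C(=O)OC)N1[C@H](Cc2ccccc2)COC1=O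
F5 | step 3 | methyl (2R,3S,4R)-4-[4-(benzyloxy)-3-methoxyphenyl]-2-[3,4-bis(benzyloxy)benzyl]-3-[(R)-4-benzyl-2-oxooxazolidine-3-carbonyl]-4-(trimethylsilyloxy)butanoate | COc1cc([C@H](O[Si](C)(C)C)[C@@H](C(=O)N2[C@H](Cc3ccccc3)COC2=O)[C@@H](Cc2ccc(OCc3ccccc3)c(OCc3ccccc3)c2)C(=O)OC)ccc1OCc1ccccc1
F6 | step 3 | methyl (2R,3S,4R)-4-[4-(benzyloxy)-3-methoxyphenyl]-2-[3,4-bis(benzyloxy)benzyl]-3-[(R)-4-benzyl-2-oxooxazolidine-3-carbonyl]-4-hydroxybutanoate | COc1cc([C@H](O)[C@@H](C(=O)N2[C@H](Cc3ccccc3)COC2=O)[C@@H](Cc2ccc(OCc3ccccc3)c(OCc3ccccc3)c2)C(=O)OC)ccc1OCc1ccccc1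
F7 | step 3 | (R)-4-benzyl-3-{(2R,3S,4R)-2-[4-(benzyloxy)-3-methoxyphenyl]-4-[3,4-bis(benzyloxy)benzyl]-5-oxooxolane-3-carbonyl}oxazolidin-2-one | COc1cc([C@@H]2OC(=O)[C@H](Cc3ccc(OCc4ccccc4)c(OCc4ccccc4)c3)[C@@H]2C(=O)N2[C@H](Cc3ccccc3)COC2=O)ccc1OCc1ccccc1
F0 | step 5 | none | none
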